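**Retrosynthetic overview**
1. Miyabenol A (12) ⇐ tetra-TIPS ether 11 by fluoride removal of four aryl silyl ethers.
2. 11 ⇐ 2 × (2R,3R)-10: the central dihydrobenzofuran (ring 2) is cut at C3–C3a and C2–O. Forward, this is a one-electron oxidative radical-cation [3+2] homodimerisation (stilbene C=C of one molecule plus the free resorcinol ring of the other), with the (2S,3S) centres set by substrate control.
3. 10 ⇐ rac-9 (resolution) ⇐ 2 × monomer 8 by the same oxidative [3+2]; this makes the ring that becomes both ring 1 and ring 3.
4. 8 ⇐ Heck coupling of 5 + 7; 5 ⇐ boronate 3 + vinyl bromide 4 (Suzuki); 3 ⇐ resorcinol 1 via bis-TMS ether 2 (meta C–H borylation); 7 ⇐ 4-iodophenol 6.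
5. Ring order: rings 1 and 3 first (identical, formed at the dimer stage), ring 2 last.

Assumption: the chromatographic enantiomer separation counts as one step. Ring 1 is the dihydrobenzofuran carrying the styryl arm, ring 2 is the central one, ring 3 carries the 3,5-dihydroxyphenyl group. The target SMILES reads as ring 1 (2R,3R), ring 2 (2S,3S), ring 3 (2R,3R), all 2,3-trans, E-alkene.

**Route**

Step 1
Reactants: 1 resorcinol
Product: 2 1,3-bis(trimethylsilyloxy)benzene
Conditions: HMDS (1.1 equiv), cat. TMSCl, neat, 100 °C; distil
Reagents that add atoms: hexamethyldisilazane, C[Si](C)(C)N[Si](C)(C)C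
Why: Quantitative O-silylation (transient protection) that makes C5 the only unhindered C–H for the next step.

Step 2
Reactants: 2 1,3-bis(trimethylsilyloxy)benzene
Product: 3 2-[3,5-bis(trimethylsilyloxy)phenyl]-4,4,5,5-tetramethyl-1,3,2-dioxaborolane
Conditions: [Ir(OMe)(cod)]2 (1 mol%), dtbpy (2 mol%), B2pin2 (0.6 equiv), cyclohexane, 80 °C, Ar; evaporate, short silica plug (hexane), use directly
Reagents that add atoms: bis(pinacolato)diboron, CC1(C)OB(OC1(C)C)B1OC(C)(C)C(C)(C)O1
Why: Sterically controlled Ir-catalysed Hartwig–Miyaura C–H borylation occurs only at C5 (meta to both OSiMe3 groups); the C–H bonds ortho to a silyloxy group are blocked.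

Step 3
Reactants: 3 aryl pinacol boronate; 4 vinyl bromide
Product: 5 5-ethenylbenzene-1,3-diol (3,5-dihydroxystyrene)
Conditions: Pd(dppf)Cl2 (3 mol%), 4 (3 equiv, 1 M in THF), 3 M aq K3PO4, THF, 50 °C, sealed; then MeOH, adjust to pH 6, BHT (trace), extract; use promptly
Reagents that add atoms: none (the vinyl group comes from reactant 4; the Bpin and TMS groups are lost)
Why: Suzuki–Miyaura vinylation of the arylboronate; the aqueous base and methanolic work-up also hydrolyse the labile aryl TMS ethers to the free resorcinol.

Step 4
Reactants: 6 4-iodophenol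
Product: 7 (4-iodophenoxy)tri(propan-2-yl)silane
Conditions: TIPSCl (1.1 equiv), imidazole, DMF, rt
Reagents that add atoms: triisopropylsilyl chloride, CC(C)[Si](Cl)(C(C)C)C(C)C
Why: Standard phenol silylation; the electron-donating, fluoride-labile TIPS ether blocks phenoxyl-radical chemistry at the para-oxygen in steps 6 and 8.

Step 5
Reactants: 5 5-ethenylbenzene-1,3-diol; 7 (4-iodophenoxy)triisopropylsilane
Product: 8 5-[(E)-2-(4-{[tri(propan-2-yl)silyl]oxy}phenyl)ethenyl]benzene-1,3-diol (4′-O-TIPS-resveratrol)
Conditions: Pd(OAc)2 (3 mol%), P(o-tol)3 (6 mol%), Et3N, MeCN, 80 °C, dark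
Reagents that add atoms: none
Why: Mizoroki–Heck arylation of the terminal alkene carbon gives the E-stilbene by syn-insertion/syn-β-hydride elimination; free phenols and the aryl TIPS ether tolerate amine base.

Step 6
Reactants: 8 (two molecules)
Product: 9 rac-5-[(2R*,3R*)-6-hydroxy-2-(4-TIPSO-phenyl)-4-[(E)-2-(4-TIPSO-phenyl)ethenyl]-2,3-dihydro-1-benzofuran-3-yl]benzene-1,3-diol (racemic 2,3-trans; ε-viniferin with both 4-hydroxyphenyl oxygens as TIPS ethers)
Conditions: FeCl3·6H2O (0.7 equiv, added in acetone), CH2Cl2/acetone 4:1, 0.1 M, 0 °C → rt, dark; aq NaHCO3/ascorbate quench; recover 8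
Reagents that add atoms: none
Why: Proposed new method: Fe(III)-mediated oxidative radical-cation formal [3+2] cycloaddition in which the 4-silyloxystilbene radical cation of one molecule is attacked, at the alkene carbon remote from the silyloxyphenyl ring, by the resorcinol carbon ortho to OH and ortho to the styryl arm of a second molecule; the resulting 4-silyloxybenzyl radical is oxidised to the cation and closed by the adjacent OH, giving the thermodynamically preferred 2,3-trans ring (both centres, racemic). The closest known reactions are the FeCl3- or photoredox-mediated oxidative [3+2] cycloaddition of phenols with electron-rich styrenes and the FeCl3·6H2O dimerisation of resveratrol to ε-viniferin.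

Step 7
Reactants: 9 racemic dimer
Product: 10 the (2R,3R)-enantiomer of 9
Conditions: preparative chiral SFC, amylose tris(3,5-dimethylphenylcarbamate) phase, CO2/i-PrOH
Reagents that add atoms: none
Why: Chromatographic resolution on a polysaccharide chiral phase supplies the single (2R,3R) enantiomer (no new stereocentre); configuration is confirmed by ECD after desilylating an aliquot to ε-viniferin of known configuration.

Step 8 (key step)
Reactants: 10 (two molecules: one reacts through its stilbene C=C, the other through its free 3,5-dihydroxyphenyl ring)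
Product: 11 miyabenol A tetra-TIPS ether (all four 4-hydroxyphenyl oxygens silylated; five resorcinol-type OH free; ring 1 2R,3R, ring 2 2S,3S, ring 3 2R,3R; E-alkene)
Conditions: FeCl3·6H2O (0.5 equiv, slow addition in acetone), CH2Cl2/acetone 4:1, 0.25 M, −20 → 0 °C, dark; stop at about 50% conversion, recycle 10
Reagents that add atoms: none
Why: Proposed new method: oxidative radical-cation formal [3+2] homodimerisation, in which Fe(III) takes one electron from the 4-silyloxystilbene of one molecule of 10 (with no free para-phenol the quinone-methide-radical 8–8′ and 3–8′ couplings are closed), the free 3,5-dihydroxyphenyl ring of a second molecule adds through its carbon ortho to one OH and para to the other to the alkene carbon remote from the silyloxyphenyl ring (the radical C–C bond formation), and the resulting 4-silyloxybenzyl radical is oxidised to the cation and closed by the adjacent phenol to the 2,3-trans ring; the new C3 centre is predicted to form by attack on the alkene face anti to the 3,5-dihydroxyphenyl group on the neighbouring C3 of the stilbene partner's own dihydrofuran (s-trans styrene rotamer), which gives the required (2S,3S) ring between two (2R,3R) rings; the closest known reaction type is the FeCl3- or photoredox-mediated oxidative [3+2] cycloaddition of phenols with electron-rich styrenes.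

Step 9
Reactants: 11 miyabenol A tetra-TIPS ether
Product: 12 miyabenol A
Conditions: TBAF (5 equiv), AcOH (5 equiv), THF, 0 °C, Ar; reversed-phase HPLC
Reagents that add atoms: none
Why: Fluoride desilylation of aryl TIPS ethers, buffered with AcOH so the acid-sensitive dihydrobenzofurans, the E-alkene and all six stereocentres are untouched.

**Compound list**
1 | resorcinol | Oc1cccc(O)c1 | starting material
2 | 1,3-bis(trimethylsilyloxy)benzene | C[Si](C)(C)Oc1cccc(O[Si](C)(C)C)c1 | intermediate
3 | 2-[3,5-bis(trimethylsilyloxy)phenyl]-4,4,5,5-tetramethyl-1,3,2-dioxaborolane | CC1(C)OB(OC1(C)C)c1cc(O[Si](C)(C)C)cc(O[Si](C)(C)C)c1 | intermediate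
4 | vinyl bromide | C=CBr | starting material
5 | 5-ethenylbenzene-1,3-diol | C=Cc1cc(O)cc(O)c1 | intermediate
6 | 4-iodophenol | Oc1ccc(I)cc1 | starting material
7 | (4-iodophenoxy)triisopropylsilane | CC(C)[Si](Oc1ccc(I)cc1)(C(C)C)C(C)C | intermediate
8 | 4′-O-TIPS-resveratrol (E) | CC(C)[Si](Oc1ccc(/C=C/c2cc(O)cc(O)c2)cc1)(C(C)C)C(C)C | intermediate
9 | rac-trans bis-TIPS ε-viniferin (racemate; (2R,3R) enantiomer drawn) | CC(C)[Si](C(C)C)(C(C)C)Oc1ccc(/C=C/c2cc(O)cc3c2[C@@H](c2cc(O)cc(O)c2)[C@H](c2ccc(O[Si](C(C)C)(C(C)C)C(C)C)cc2)O3)cc1 | intermediate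
10 | (2R,3R)-bis-TIPS ε-viniferin | CC(C)[Si](C(C)C)(C(C)C)Oc1ccc(/C=C/c2cc(O)cc3c2[C@@H](c2cc(O)cc(O)c2)[C@H](c2ccc(O[Si](C(C)C)(C(C)C)C(C)C)cc2)O3)cc1 | intermediate
11 | miyabenol A tetra-TIPS ether | CC(C)[Si](C(C)C)(C(C)C)Oc1ccc(/C=C/c2cc(O)cc3c2[C@@H](c2cc(O)cc4c2[C@H](c2cc(O)cc5c2[C@@H](c2cc(O)cc(O)c2)[C@H](c2ccc(O[Si](C(C)C)(C(C)C)C(C)C)cc2)O5)[C@@H](c2ccc(O[Si](C(C)C)(C(C)C)C(C)C)cc2)O4)[C@H](c2ccc(O[Si](C(C)C)(C(C)C)C(C)C)cc2)O3)cc1 | intermediate
12 | miyabenol A | Oc1ccc(/C=C/c2cc(O)cc3c2[C@@H](c2cc(O)cc4c2[C@H](c2cc(O)cc5c2[C@@H](c2cc(O)cc(O)c2)[C@H](c2ccc(O)cc2)O5)[C@@H](c2ccc(O)cc2)O4)[C@H](c2ccc(O)cc2)O3)cc1 | target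

**Totals**
Total steps: 9. Longest linear sequence: 8 (steps 1, 2, 3, 5, 6, 7, 8, 9 from resorcinol).

**Steps most likely to fail**
1. Step 8. Risks: attack by the other phenolic ring or by the position between the two OH groups, intramolecular capture, the wrong alkene face, and further oligomerisation, since 11 is still both donor and acceptor. Fallback: give up the homodimerisation and cross-couple two differentiated halves. The stilbene partner is 10 with its three phenols acetylated (no nucleophilic ring). The phenol partner is an analogue of 10 carrying an aryl bromide in place of the styryl arm (no oxidisable alkene). The (E)-4-silyloxystyryl arm is then installed last by Heck coupling.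
2. Step 6. Risks: competing 8–8′ radical-cation dimerisation (indane-type products), attack between the two OH groups, and over-reaction of 9. Fallback: build the trans-2,3-diaryl-dihydrobenzofuran without oxidative coupling, by enantioselective Rh(II)-carbene C–H insertion of a benzyl aryl ether (donor/donor carbene) followed by C3 epimerisation. This gives (2R,3R)-10 directly and also removes the resolution.
3. Step 3. Risks: protodeboronation or sluggish coupling once the TMS ethers hydrolyse to phenoxides, loss of volatile vinyl bromide, and polymerisation of 5. Fallback: carry the two-carbon unit on the other partner. Couple 7 with potassium vinyltrifluoroborate to give 4-(TIPSO)styrene, then join it to boronate 3 by an oxidative boron-Heck reaction (Pd(II), O2) and hydrolyse the TMS ethers to reach 8.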